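The numbers in the tables were generated by integration with constants of no real substance, and the scatter is random.

The easy step comes first: starting material takes one coupling partner to first product. First product then adds a second partner to give bis adduct, and bis adduct a third to give triple product, while first product can also meet starting material and give side product.

| setting | oak | larch | north-east | south | west |
|---|---|---|---|---|---|
| starting material | 0.050 M | 0.050 M | 0.050 M | 0.050 M | 0.050 M (fed, over 8.0 min) |
| coupling partner | 0.0525 M | 0.10 M | 0.0525 M | 0.0525 M (fed, over 8.0 min) | 0.0525 M |
| remark | run made earlier | run made earlier | everything together at the start | all else is in the flask from the start; the feed brings no volume worth counting | all else is in the flask from the start; the feed brings no volume worth counting |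
| time |  |  | 10 min | 10 min | 10 min |

- oak (time / min: bis adduct / %, triple product / %): 1.33: 3.3, 3.3; 2.50: 2.9, 2.7; 4.00: 4.8, 4.2; 5.00: 3.9, 7.7; 6.00: 1.9, 5.9
- larch (time / s: bis adduct / %, triple product / %): 10.0: 0, 0; 30.0: 4.4, 3.6; 60.0: 4.6, 9.2; 80.0: 6.1, 14.7; 120: 4.8, 19.4

(standard deviation of a reading: 1 percentage point)

- a species is counted by the starting material in it: one side product counts as two
- the numbers in the tables scatter with a standard deviation of 1 percentage point
- what may be going on: starting material + coupling partner -> first product; coupling partner + first product -> bis adduct; coupling partner + bis adduct -> triple product; coupling partner + triple product <-> tetra adduct; bis adduct -> over-reaction product; starting material + first product -> side product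

- the flask that comes out highest in share of bis adduct in bis adduct plus triple product, or "all alike" when all lie within 1.5 percentage points (north-east / south / west / all alike)
- share of bis adduct in bis adduct plus triple product at the end, north-east
- share of bis adduct in bis adduct plus triple product at the end, south
- share of bis adduct in bis adduct plus triple product at the end, west

The runs hold an oddity. Larch has twice the partner of oak, and its triple product reads 19.4% at 120 s against 7.7% in oak at 5.00 min. Yet bis adduct averages only 5.17% over the larch readings from 60.0 s on and 3.53% over the oak readings from 4.00 min on.

A balance clears this up. Bis adduct is both made and lost by a step carrying c(coupling partner), so on a plateau that concentration cancels, and c(first product)/c(bis adduct) equals s, the third-step constant over the second. Equal reactivity, the statistical zero, is s = 1. First product is unread, so counting everything outside bis adduct and triple product as first product, larch reads a selectivity factor s of 14.6. The share then follows as 1/(1 + s·c(triple product)/c(first product)).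

Oak, the north-east recipe, reads 37.3%. Either slow feed should raise triple product per first product, so the flask picked here is north-east.

The forecast says south, with 33%, 40% and 25% for north-east, south and west; of south it says “Bis adduct forms late and has little time to go on”.

The flasks give 33.6%, 24.6% and 14.1%, so north-east stands highest.

    starting material + coupling partner → first product (k = 1.46 /M/s)
    coupling partner + first product → bis adduct (k = 0.0837 /M/s)
    coupling partner + bis adduct → triple product (k = 1.30 /M/s)
    coupling partner + triple product ⇌ tetra adduct (K = 7.30 /M, k = 2.12 /M/s)
    bis adduct → over-reaction product (k = 1.03 × 10⁻⁵ /s)
    starting material + first product → side product (k = 0.197 /M/s)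

North-east ends with 59.9% first product and 7.43% triple product, and s turns these into 35.6%, against 33.6%. The neighbour charged with 0.089 M of partner, all else held, ends with 48.7% first product and 36.6% triple product. The same reckoning gives 8.36%, and that flask gives 8.37%.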